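**Strategy.** Ring A (C1, C10–C14) carries oxygen on every carbon from C11 to C14, so it is treated as a masked cyclohexa-1,3-diene whose C1–C10 bond closes a trienoate. A Z-selective Julia–Kocienski olefination joins an L-arabinose-derived allylic sulfone (C6–C12) to a (Z)-formyl methacrylate (C13, C14, C1, C2) at C12=C13. The triene then undergoes thermal 6π-electrocyclization, which forms the quaternary C1–C10 bond and sets C1 and C10 under control of the furanose stereocentre C9. Dihydroxylation and directed epoxidation of the diene, indium-mediated dienylation of the sugar lactol (C5–C6) and ring-closing metathesis (C3=C4) complete the bicyclo[8.4.0] core.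

Key step: step 14

Remark 1: atoms carry briarane numbers (C1 quaternary ring-fusion carbon with CH3-15, C2–C9 ten-membered ring, C10, C11–C14 ring A, C16 exocyclic CH2, C17/CH3-18, C19 lactone C=O, CH3-20 on C11). Sugar C1–C5 become C6–C10. β is the face of CH3-15.
Remark 2: C17 is formed without control in step 4 and is carried as both epimers (drawn without configuration) until it is fixed in step 27.

Step 1
Reactants: 1 L-arabinose
Product: 2 5-O-TBDPS-L-arabinofuranose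
Conditions: TBDPSCl, pyridine, 0 °C → rt
Reagents that add atoms: tert-butyl(chloro)diphenylsilane, CC(C)(C)[Si](Cl)(c1ccccc1)c1ccccc1
Why: Selective silylation: the bulky silyl chloride reacts only with the primary 5-OH, which fixes the sugar as a furanose; sugar C2 and C4 are the future C7 and C9.

Step 2
Reactants: 2 5-O-TBDPS-L-arabinofuranose
Product: 3 5-O-TBDPS-1,2-O-isopropylidene-β-L-arabinofuranose
Conditions: Me2C(OMe)2, TsOH·H2O (cat.), acetone, rt
Reagents that add atoms: 2,2-dimethoxypropane, COC(C)(C)OC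
Why: Acetalization gives the cis-fused 1,2-acetonide (anomeric oxygen forced cis to O2) and leaves O3–H as the only free hydroxyl.

Step 3
Reactants: 3 5-O-TBDPS-1,2-O-isopropylidene-β-L-arabinofuranose
Product: 4 5-O-TBDPS-1,2-O-isopropylidene-β-L-threo-pentofuranos-3-ulose
Conditions: Dess–Martin periodinane, NaHCO3, CH2Cl2, rt
Reagents that add atoms: none
Why: Dess–Martin oxidation of the only free (secondary) alcohol gives the ketone that will become C8.

Step 4
Reactants: 4 3-ulose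
Product: 5 3-C-[1-(tert-butoxycarbonyl)ethyl] tertiary alcohol (L-lyxo, C17 epimers)
Conditions: Zn (activated), THF, 45 °C
Reagents that add atoms: tert-butyl 2-bromopropanoate, CC(Br)C(=O)OC(C)(C)C
Why: Reformatsky reaction: the zinc enolate adds from the convex face, anti to both the 1,2-acetonide and the C4 side chain, which sets C8 (OH cis to O7); C17 forms as both epimers and is fixed in step 27.

Step 5
Reactants: 5 Reformatsky adduct
Product: 6 primary alcohol (C10–OH)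
Conditions: Bu4NF, THF, 0 °C
Reagents that add atoms: none
Why: Fluoride cleaves the silyl ether; the tert-butyl ester and acetonide are inert.

Step 6
Reactants: 6 primary alcohol
Product: 7 C10 aldehyde
Conditions: Dess–Martin periodinane, NaHCO3, CH2Cl2, 0 °C
Reagents that add atoms: none
Why: Dess–Martin oxidation under buffered, non-basic conditions spares the α-alkoxy stereocentre C9; the tertiary alcohol does not react.

Step 7
Reactants: 7 C10 aldehyde
Product: 8 (E)-2-methyl enal (C10=C11, C12 aldehyde)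
Conditions: PhMe, 80 °C
Reagents that add atoms: 2-(triphenyl-λ5-phosphanylidene)propanal, CC(C=O)=P(c1ccccc1)(c1ccccc1)c1ccccc1
Why: Wittig olefination with a stabilized ylide gives the E alkene, which places C9 trans to C12 as the later triene terminus requires.

Step 8
Reactants: 8 (E)-enal
Product: 9 (E)-allylic alcohol
Conditions: NaBH4, CeCl3·7H2O, MeOH, −40 °C
Reagents that add atoms: none
Why: Luche 1,2-reduction of the enal without conjugate reduction or attack on the ester.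

Step 9
Reactants: 9 allylic alcohol
Product: 10 allylic 1-tert-butyltetrazol-5-yl sulfide
Conditions: PPh3, iPrO2CN=NCO2iPr, THF, 0 °C
Reagents that add atoms: 1-tert-butyl-1H-tetrazole-5-thiol, CC(C)(C)n1nnnc1S
Why: Mitsunobu thioetherification of the primary allylic alcohol (SN2, no allylic shift); the tertiary 8-OH does not react.

Step 10
Reactants: 10 sulfide
Product: 11 8-O-triethylsilyl sulfide
Conditions: Et3SiOTf, 2,6-lutidine, CH2Cl2, −40 → 0 °C
Reagents that add atoms: triethylsilyl trifluoromethanesulfonate, CC[Si](CC)(CC)OS(=O)(=O)C(F)(F)F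
Why: Silylation removes the only acidic O–H (and the retro-aldol pathway) before the carbanion chemistry of step 14.

Step 11
Reactants: 11 silylated sulfide
Product: 12 east fragment, allylic 1-tert-butyltetrazol-5-yl sulfone
Conditions: (NH4)6Mo7O24·4H2O (cat.), 30% H2O2, EtOH, 0 °C → rt
Reagents that add atoms: hydrogen peroxide, OO
Why: Molybdate-catalysed oxidation of sulfide to sulfone; the trisubstituted alkene and silyl ether are untouched.

Step 12
Reactants: 13 3-methylfuran-2-carboxylic acid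
Product: 14 5-hydroxy-3-methylfuran-2(5H)-one
Conditions: O2, hν, rose bengal (cat.), MeOH, 0 °C
Reagents that add atoms: oxygen, O=O
Why: [4+2] addition of singlet oxygen to the furan and decarboxylative fragmentation of the endoperoxide give the hydroxybutenolide.

Step 13
Reactants: 14 5-hydroxy-3-methylfuran-2(5H)-one
Product: 15 west fragment, benzyl (2Z)-2-methyl-4-oxobut-2-enoate
Conditions: BnBr, K2CO3, DMF, 0 °C
Reagents that add atoms: benzyl bromide, BrCc1ccccc1
Why: O-alkylation of the ring-opened carboxylate of the pseudo-acid gives the open formyl ester, whose Z geometry is inherited from the five-membered ring.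

Step 14
Reactants: 12 east sulfone; 15 west aldehyde
Product: 17 ring A cyclohexa-1,3-diene (C1: CH3 β, CO2Bn α; C10: H α, furanosyl β), via trienoate 16 (not isolated)
Conditions: 12, KN(SiMe3)2, DME, −78 °C; then 15, −78 °C → rt; then PhMe, 95 °C
Reagents that add atoms: none
Why: The potassium salt of 12 adds to 15 and the adduct collapses by Smiles rearrangement with loss of SO2 and the tetrazololate (Julia–Kocienski olefination), the 1-tert-butyltetrazolyl sulfone favouring the Z alkene C12=C13; the (2Z,4Z,6E)-trienoate 16 then closes by thermal disrotatory 6π-electrocyclization to form C1–C10. The closest known reaction type is the one-pot olefination/6π-electrocyclization of (Z)-hexatrienes to cyclohexa-1,3-dienes, including cases that create a quaternary carbon. Ring A closes in the six-electron electrocyclic mode by bonding of the two triene termini. Disrotation puts the inside groups (CO2Bn on C1, H on C10) cis and the outside groups (CH3-15, C9) cis, which is the relative configuration of C1 and C10; the absolute sense comes from C9, whose C–H bond eclipses C10=C11 to avoid allylic 1,3-strain with CH3-20, so that C1 bonds to the face of C10 opposite the bulky quaternary C8. The step needs Z geometry at C12=C13 and C1=C14 and no competing hydrogen shift: the sulfone type secures the first, the butenolide origin of 15 the second, and the inside substituent on C1 is an ester with no hydrogen for a [1,7]-shift.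

Step 15
Reactants: 17 ring A diene
Product: 18 11α,12α-diol
Conditions: OsO4 (cat.), NMO, acetone/H2O, 0 °C
Reagents that add atoms: 4-methylmorpholine 4-oxide, C[N+]1([O-])CCOCC1; water, O
Why: Upjohn dihydroxylation attacks the more electron-rich trisubstituted C11=C12 bond from the α face, anti to the pseudo-axial CH3-15 and the C9 substituent, setting C11 and C12.

Step 16
Reactants: 18 diol
Product: 19 13α,14α-epoxy diol
Conditions: VO(acac)2 (cat.), t-BuOOH, CH2Cl2, 0 °C → rt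
Reagents that add atoms: tert-butyl hydroperoxide, CC(C)(C)OO
Why: Hydroxyl-directed vanadium epoxidation delivers oxygen syn to the allylic 12-OH, also the face away from CH3-15, setting C13 and C14.

Step 17
Reactants: 19 epoxy diol
Product: 20 12-butanoate
Conditions: (PrCO)2O, Et3N, DMAP (cat.), CH2Cl2, 0 °C
Reagents that add atoms: butanoic anhydride, CCCC(=O)OC(=O)CCC
Why: Selective acylation of the secondary 12-OH; the tertiary 11-OH does not react.

Step 18
Reactants: 20 12-butanoate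
Product: 21 11-O-trimethylsilyl ether
Conditions: 1-(trimethylsilyl)imidazole, CH2Cl2, 35 °C
Reagents that add atoms: 1-(trimethylsilyl)imidazole, C[Si](C)(C)n1ccnc1
Why: Neutral silylation masks the tertiary 11-OH, which is cis-1,3 to the C2 carboxyl and would give a γ-lactone once that carboxyl is activated.

Step 19
Reactants: 21 benzyl ester
Product: 22 C2 carboxylic acid
Conditions: H2 (1 atm), Pd/C, EtOAc, rt
Reagents that add atoms: none
Why: Hydrogenolysis of the benzyl ester; no alkene remains and the non-benzylic epoxide is inert.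

Step 20
Reactants: 22 C2 carboxylic acid
Product: 24 vinyl ketone (C2=O, C3=CH2), via acid chloride 23 (not isolated)
Conditions: Me2C=C(Cl)NMe2, CH2Cl2, 0 °C → rt; then Bu3SnCH=CH2, Pd(PPh3)4 (cat.), THF, 50 °C
Reagents that add atoms: tributyl(ethenyl)stannane, C=C[Sn](CCCC)(CCCC)CCCC
Why: Acid chloride formation under neutral conditions followed by Stille acylation gives the enone without touching the epoxide or esters.

Step 21
Reactants: 24 vinyl ketone
Product: 25 (2S)-allylic alcohol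
Conditions: (R)-2-methyl-CBS-oxazaborolidine (cat.), catecholborane, PhMe, −78 °C
Reagents that add atoms: none
Why: Corey–Bakshi–Shibata reduction: with quaternary C1 as the large and vinyl as the small substituent the (R)-catalyst gives the (2S)-alcohol under reagent control.

Step 22
Reactants: 25 allylic alcohol
Product: 26 furanose lactol (C6 hemiacetal; 7-OH, 8-OH, 11-OH free)
Conditions: AcOH/H2O (4:1), 55 °C
Reagents that add atoms: none
Why: Aqueous acid hydrolyses the anomeric acetonide and both silyl ethers, while the tert-butyl ester, butanoate and the deactivated epoxide (flanked by quaternary C1 and acyloxy C12) persist.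

Step 23
Reactants: 26 lactol
Product: 27 (6R)-buta-1,3-dien-2-yl carbinol (open chain; 6,7-syn)
Conditions: In (powder), THF/H2O (1:1), rt
Reagents that add atoms: 1,4-dibromobut-2-yne, BrCC#CCBr
Why: Barbier-type indium-mediated buta-1,3-dien-2-ylation of the open hydroxy-aldehyde tautomer; chelation of indium between the aldehyde oxygen and the free 7-OH gives the 6,7-syn diol, setting C6 and freeing 9-OH.

Step 24
Reactants: 27 dienyl pentaol
Product: 28 6,7-O-isopropylidene derivative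
Conditions: Me2C(OMe)2, CSA (cat.), CH2Cl2, 0 °C
Reagents that add atoms: 2,2-dimethoxypropane, COC(C)(C)OC
Why: Acetonide formation on the only 1,2-diol made of two secondary alcohols (trans-dioxolane from the syn diol) leaves 2-OH and the hindered 9-OH free.

Step 25
Reactants: 28 acetonide
Product: 29 2,9-diacetate
Conditions: Ac2O, pyridine, DMAP (cat.), rt → 40 °C
Reagents that add atoms: acetic anhydride, CC(=O)OC(C)=O
Why: Acetylation of both secondary alcohols; the tertiary 8-OH and 11-OH do not react.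

Step 26
Reactants: 29 diacetate
Product: 30 γ-lactone (C19–O7) with free 6-OH (C17 epimers)
Conditions: CF3CO2H/CH2Cl2 (1:4), trace H2O, 0 °C
Reagents that add atoms: none
Why: Acid removes the acetonide and the tert-butyl ester and the hydroxy acid lactonizes onto O7, the only free γ-hydroxyl now that O9 is acetylated (γ preferred over the δ-lactone to O6).

Step 27
Reactants: 30 lactone (C17 epimers)
Product: 31 (17R)-lactone
Conditions: DBU (0.3 equiv), PhMe, 40 °C
Reagents that add atoms: none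
Why: Base-catalysed epimerization of the lactone α-carbon favours the epimer with CH3-18 trans to the bulky C9 substituent on the adjacent quaternary C8 (cis to the small 8-OH), which is the 17R configuration.

Step 28
Reactants: 31 (6R)-allylic alcohol
Product: 32 (6S)-allylic chloride
Conditions: PPh3, Cl3CC(O)CCl3, CH2Cl2, −20 → 0 °C
Reagents that add atoms: hexachloropropan-2-one, O=C(C(Cl)(Cl)Cl)C(Cl)(Cl)Cl
Why: Appel-type chlorination proceeds by SN2 with inversion and without allylic transposition; the tertiary alcohols do not react.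

Step 29
Reactants: 32 allylic chloride
Product: 33 CNP0273377.1
Conditions: second-generation Hoveyda–Grubbs catalyst (10 mol %), PhMe (1 mM), 80 °C
Reagents that add atoms: none
Why: Ring-closing metathesis joins the C2 vinyl group to the monosubstituted terminus of the diene (the 1,1-disubstituted C5=C16 alkene does not engage) and closes the ten-membered ring; the strain of the trans-fused bicyclo[8.4.0] system should impose the Z geometry at C3=C4.

**Compound list**

1 | L-arabinose (aldehydo form drawn) | OC[C@H](O)[C@H](O)[C@@H](O)C=O | starting material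
2 | 5-O-(tert-butyldiphenylsilyl)-L-arabinofuranose (anomers) | CC(C)(C)[Si](c1ccccc1)(c1ccccc1)OC[C@@H]1OC(O)[C@H](O)[C@H]1O | intermediate
3 | 5-O-(tert-butyldiphenylsilyl)-1,2-O-isopropylidene-β-L-arabinofuranose | CC(C)(C)[Si](c1ccccc1)(c1ccccc1)OC[C@@H]1O[C@@H]2OC(C)(C)O[C@@H]2[C@H]1O | intermediate
4 | 5-O-(tert-butyldiphenylsilyl)-1,2-O-isopropylidene-β-L-threo-pentofuranos-3-ulose | CC(C)(C)[Si](c1ccccc1)(c1ccccc1)OC[C@@H]1O[C@@H]2OC(C)(C)O[C@@H]2C1=O | intermediate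
5 | 5-O-(tert-butyldiphenylsilyl)-3-C-[1-(tert-butoxycarbonyl)ethyl]-1,2-O-isopropylidene-β-L-lyxofuranose (sugar C3 = C8; both C17 epimers) | CC(C)(C)[Si](c1ccccc1)(c1ccccc1)OC[C@@H]1O[C@@H]2OC(C)(C)O[C@@H]2[C@@]1(O)C(C)C(=O)OC(C)(C)C | intermediate
6 | 3-C-[1-(tert-butoxycarbonyl)ethyl]-1,2-O-isopropylidene-β-L-lyxofuranose (C17 epimers) | OC[C@@H]1O[C@@H]2OC(C)(C)O[C@@H]2[C@@]1(O)C(C)C(=O)OC(C)(C)C | intermediate
7 | the corresponding 5-aldehyde (C10 aldehyde; C17 epimers) | O=C[C@@H]1O[C@@H]2OC(C)(C)O[C@@H]2[C@@]1(O)C(C)C(=O)OC(C)(C)C | intermediate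
8 | (E)-2-methyl enal on the furanose (C10=C11, C12 aldehyde; 8-OH free; C17 epimers) | O=C/C(C)=C/[C@@H]1O[C@@H]2OC(C)(C)O[C@@H]2[C@@]1(O)C(C)C(=O)OC(C)(C)C | intermediate
9 | (E)-allylic alcohol (C12–OH; C17 epimers) | OC/C(C)=C/[C@@H]1O[C@@H]2OC(C)(C)O[C@@H]2[C@@]1(O)C(C)C(=O)OC(C)(C)C | intermediate
10 | (E)-allylic 1-tert-butyl-1H-tetrazol-5-yl sulfide (8-OH free; C17 epimers) | CC(C)(C)n1nnnc1SC/C(C)=C/[C@@H]2O[C@@H]3OC(C)(C)O[C@@H]3[C@@]2(O)C(C)C(=O)OC(C)(C)C | intermediate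
11 | 8-O-triethylsilyl ether of 10 (C17 epimers) | CC(C)(C)n1nnnc1SC/C(C)=C/[C@@H]2O[C@@H]3OC(C)(C)O[C@@H]3[C@@]2(O[Si](CC)(CC)CC)C(C)C(=O)OC(C)(C)C | intermediate
12 | east fragment: (E)-allylic 1-tert-butyl-1H-tetrazol-5-yl sulfone (C6–C12, C17–C20; C17 epimers) | CC(C)(C)n1nnnc1S(=O)(=O)C/C(C)=C/[C@@H]2O[C@@H]3OC(C)(C)O[C@@H]3[C@@]2(O[Si](CC)(CC)CC)C(C)C(=O)OC(C)(C)C | intermediate
13 | 3-methylfuran-2-carboxylic acid | Cc1ccoc1C(=O)O | starting material
14 | 5-hydroxy-3-methylfuran-2(5H)-one (racemic hemiacetal) | CC1=CC(O)OC1=O | intermediate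
15 | west fragment: benzyl (2Z)-2-methyl-4-oxobut-2-enoate | O=C/C=C(C)\C(=O)OCc1ccccc1 | intermediate
16 | benzyl (2Z,4Z,6E)-2,6-dimethyl-7-(furanosyl)hepta-2,4,6-trienoate (C17 epimers) | O=C(OCc1ccccc1)/C(C)=C\C=C/C(C)=C/[C@@H]2O[C@@H]3OC(C)(C)O[C@@H]3[C@@]2(O[Si](CC)(CC)CC)C(C)C(=O)OC(C)(C)C | intermediate
17 | ring A diene: C1 (CH3 β, CO2Bn α), C10 (H α, furanosyl β), C11=C12, C13=C14 (C17 epimers) | O=C(OCc1ccccc1)[C@@]2(C)C=CC=C(C)[C@@H]2[C@@H]3O[C@@H]4OC(C)(C)O[C@@H]4[C@@]3(O[Si](CC)(CC)CC)C(C)C(=O)OC(C)(C)C | intermediate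
18 | 11α,12α-diol with C13=C14 (C17 epimers) | O=C(OCc1ccccc1)[C@@]2(C)C=C[C@@H](O)[C@@](C)(O)[C@@H]2[C@@H]3O[C@@H]4OC(C)(C)O[C@@H]4[C@@]3(O[Si](CC)(CC)CC)C(C)C(=O)OC(C)(C)C | intermediate
19 | 13α,14α-epoxy-11α,12α-diol (C17 epimers) | O=C(OCc1ccccc1)[C@@]2(C)[C@H]3O[C@H]3[C@@H](O)[C@@](C)(O)[C@@H]2[C@@H]3O[C@@H]4OC(C)(C)O[C@@H]4[C@@]3(O[Si](CC)(CC)CC)C(C)C(=O)OC(C)(C)C | intermediate
20 | 12-butanoate of 19 (C17 epimers) | O=C(OCc1ccccc1)[C@@]2(C)[C@H]3O[C@H]3[C@@H](OC(=O)CCC)[C@@](C)(O)[C@@H]2[C@@H]3O[C@@H]4OC(C)(C)O[C@@H]4[C@@]3(O[Si](CC)(CC)CC)C(C)C(=O)OC(C)(C)C | intermediate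
21 | 11-O-trimethylsilyl ether of 20 (C17 epimers) | O=C(OCc1ccccc1)[C@@]2(C)[C@H]3O[C@H]3[C@@H](OC(=O)CCC)[C@@](C)(O[Si](C)(C)C)[C@@H]2[C@@H]3O[C@@H]4OC(C)(C)O[C@@H]4[C@@]3(O[Si](CC)(CC)CC)C(C)C(=O)OC(C)(C)C | intermediate
22 | C2 carboxylic acid (C17 epimers) | OC(=O)[C@@]1(C)[C@H]2O[C@H]2[C@@H](OC(=O)CCC)[C@@](C)(O[Si](C)(C)C)[C@@H]1[C@@H]3O[C@@H]4OC(C)(C)O[C@@H]4[C@@]3(O[Si](CC)(CC)CC)C(C)C(=O)OC(C)(C)C | intermediate
23 | C2 acid chloride (C17 epimers) | ClC(=O)[C@@]1(C)[C@H]2O[C@H]2[C@@H](OC(=O)CCC)[C@@](C)(O[Si](C)(C)C)[C@@H]1[C@@H]3O[C@@H]4OC(C)(C)O[C@@H]4[C@@]3(O[Si](CC)(CC)CC)C(C)C(=O)OC(C)(C)C | intermediate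
24 | vinyl ketone (C2=O, C3=CH2; C17 epimers) | C=CC(=O)[C@@]1(C)[C@H]2O[C@H]2[C@@H](OC(=O)CCC)[C@@](C)(O[Si](C)(C)C)[C@@H]1[C@@H]3O[C@@H]4OC(C)(C)O[C@@H]4[C@@]3(O[Si](CC)(CC)CC)C(C)C(=O)OC(C)(C)C | intermediate
25 | (2S)-allylic alcohol (C17 epimers) | C=C[C@H](O)[C@@]1(C)[C@H]2O[C@H]2[C@@H](OC(=O)CCC)[C@@](C)(O[Si](C)(C)C)[C@@H]1[C@@H]3O[C@@H]4OC(C)(C)O[C@@H]4[C@@]3(O[Si](CC)(CC)CC)C(C)C(=O)OC(C)(C)C | intermediate
26 | furanose lactol (C6 hemiacetal, anomers; 2-OH, 7-OH, 8-OH, 11-OH free; C17 epimers) | C=C[C@H](O)[C@@]1(C)[C@H]2O[C@H]2[C@@H](OC(=O)CCC)[C@@](C)(O)[C@@H]1[C@@H]3OC(O)[C@H](O)[C@@]3(O)C(C)C(=O)OC(C)(C)C | intermediate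
27 | (6R)-buta-1,3-dien-2-yl carbinol, open chain with 2-, 6-, 7-, 8-, 9-, 11-OH free (C17 epimers) | C=C[C@H](O)[C@@]1(C)[C@H]2O[C@H]2[C@@H](OC(=O)CCC)[C@@](C)(O)[C@@H]1[C@H](O)[C@](O)(C(C)C(=O)OC(C)(C)C)[C@@H](O)[C@H](O)C(=C)C=C | intermediate
28 | 6,7-O-isopropylidene derivative of 27 (C17 epimers) | C=C[C@H](O)[C@@]1(C)[C@H]2O[C@H]2[C@@H](OC(=O)CCC)[C@@](C)(O)[C@@H]1[C@H](O)[C@](O)(C(C)C(=O)OC(C)(C)C)[C@H]3OC(C)(C)O[C@@H]3C(=C)C=C | intermediate
29 | 2,9-diacetate of 28 (C17 epimers) | C=C[C@H](OC(C)=O)[C@@]1(C)[C@H]2O[C@H]2[C@@H](OC(=O)CCC)[C@@](C)(O)[C@@H]1[C@H](OC(C)=O)[C@](O)(C(C)C(=O)OC(C)(C)C)[C@H]3OC(C)(C)O[C@@H]3C(=C)C=C | intermediate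
30 | γ-lactone (C19–O7) with 6-OH and 8-OH free (C17 epimers) | C=C[C@H](OC(C)=O)[C@@]1(C)[C@H]2O[C@H]2[C@@H](OC(=O)CCC)[C@@](C)(O)[C@@H]1[C@H](OC(C)=O)[C@]1(O)C(C)C(=O)O[C@H]1[C@H](O)C(=C)C=C | intermediate
31 | (17R)-lactone, (6R)-alcohol | C=C[C@H](OC(C)=O)[C@@]1(C)[C@H]2O[C@H]2[C@@H](OC(=O)CCC)[C@@](C)(O)[C@@H]1[C@H](OC(C)=O)[C@]1(O)[C@@H](C)C(=O)O[C@H]1[C@H](O)C(=C)C=C | intermediate
32 | (6S)-allylic chloride, metathesis precursor | C=C[C@H](OC(C)=O)[C@@]1(C)[C@H]2O[C@H]2[C@@H](OC(=O)CCC)[C@@](C)(O)[C@@H]1[C@H](OC(C)=O)[C@]1(O)[C@@H](C)C(=O)O[C@H]1[C@H](C(=C)C=C)Cl | intermediate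
33 | CNP0273377.1 | C=C1/C=C\[C@H](OC(C)=O)[C@@]2(C)[C@H]3O[C@H]3[C@@H](OC(=O)CCC)[C@@](C)(O)[C@@H]2[C@H](OC(C)=O)[C@]2(O)[C@@H](C)C(=O)O[C@H]2[C@H]1Cl | target

**Summary**

Total step count: 29. Longest linear sequence: 27 steps (steps 1–11, 14–29).

Steps most likely to fail:

1. Step 14. The olefination may lose Z selectivity with the conjugated aldehyde, so that a (4E)-triene that cannot cyclize accumulates. The allylic sulfonyl carbanion may also open the furanose by β-elimination, or the facial bias of the ring closure may be too small. The fallback sets out from 8 and comes back at 16 (and from there 17), with the central alkene masked as an alkyne. Enal 8 is homologated with dimethyl (1-diazo-2-oxopropyl)phosphonate, K2CO3 and MeOH (Seyferth–Gilbert homologation) to the (E)-enyne tertiary alcohol F1. Silylation (Et3SiOTf, 2,6-lutidine) gives the triethylsilyl ether F2. Sonogashira coupling (Pd(PPh3)4, CuI, Et3N) with benzyl (2Z)-3-iodo-2-methylprop-2-enoate F3 (from (Z)-3-iodo-2-methylprop-2-en-1-ol by oxidation and benzylation) gives the dienyne F4. Cis-semi-reduction with Zn/Cu/Ag couple in MeOH/H2O then gives trienoate 16, which is heated as in step 14.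

2. Step 29. Oligomerization may outrun closure of the ten-membered ring, initiation at the hindered C2 vinyl group may be slow, or the E alkene may form. The fallback sets out from 22 and comes back at 33; it closes the ring at C5–C6 by a Nozaki–Hiyama–Kishi reaction.
 - C2 side: acid 22 is converted (Me2C=C(Cl)NMe2; then ethynyltrimethylsilane, Pd(PPh3)4, CuI, Et3N) into the silyl ynone F5, and (R)-CBS reduction gives the (2R)-propargylic alcohol F6.
 - C6 end: CSA in acetone/H2O removes both silyl ethers and moves the acetonide to O7/O8, giving the lactol F7. NaBH4 opens it to the 6,9-diol F8. The primary alcohol is silylated (Et3SiCl, imidazole) to F9, and Ac2O/DMAP gives the 2,9-diacetate F10.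
 - Lactone: CF3CO2H gives the lactone primary alcohol F11 (C17 epimers), and DBU gives its (17R)-epimer F12.
 - Iododiene: desilylative Sonogashira coupling with (1-bromoethenyl)trimethylsilane (Pd(PPh3)4, CuI, CsF) gives the enyne F13. Zn/Cu/Ag couple gives the (Z)-dienylsilane F14, and N-iodosuccinimide gives the 2-iodo-1,3-diene F15.
 - Ring closure: Dess–Martin oxidation gives aldehyde F16, and CrCl2 with NiCl2 (cat.) in DMSO/THF closes the ring to the macrocyclic 6-alcohol F17. Its C6 epimers are converged by Dess–Martin oxidation to the dienone F18 and (R)-CBS reduction back to (6R)-F17. Chlorination as in step 28 gives 33.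

3. Step 27. The base may cause retro-aldol cleavage of the β-hydroxy lactone or acyl migration, or the thermodynamic preference may be too small. The fallback sets out from 4 and comes back at 5 as its single (17R)-epimer; it sets C17 with a chiral auxiliary. Ketone 4 is treated with (4S)-4-benzyl-3-(2-bromopropanoyl)-1,3-oxazolidin-2-one and SmI2 in THF at −78 °C. The chelated samarium enolate reacts on its face away from the benzyl group and on the convex face of the ketone, giving the imide F19. LiOH/H2O2 gives the acid F20, and tert-butyl 2,2,2-trichloroacetimidate gives the (17R)-tert-butyl ester F21. F21 is one of the two components of 5 and is taken through steps 5–26 to 31 without step 27.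

Further compounds
F1 | step 14 | (E)-enyne tertiary alcohol from 8 | C#C/C(C)=C/[C@@H]1O[C@@H]2OC(C)(C)O[C@@H]2[C@@]1(O)C(C)C(=O)OC(C)(C)C
F2 | step 14 | 8-O-triethylsilyl ether of F1 | C#C/C(C)=C/[C@@H]1O[C@@H]2OC(C)(C)O[C@@H]2[C@@]1(O[Si](CC)(CC)CC)C(C)C(=O)OC(C)(C)C
F3 | step 14 | benzyl (2Z)-3-iodo-2-methylprop-2-enoate | O=C(OCc1ccccc1)/C(C)=C\I
F4 | step 14 | benzyl (2Z,6E)-dien-4-ynoate (dienyne) | O=C(OCc1ccccc1)/C(C)=C\C#C/C(C)=C/[C@@H]2O[C@@H]3OC(C)(C)O[C@@H]3[C@@]2(O[Si](CC)(CC)CC)C(C)C(=O)OC(C)(C)C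
F5 | step 29 | trimethylsilyl ynone at C2 | C[Si](C)(C)C#CC(=O)[C@@]1(C)[C@H]2O[C@H]2[C@@H](OC(=O)CCC)[C@@](C)(O[Si](C)(C)C)[C@@H]1[C@@H]3O[C@@H]4OC(C)(C)O[C@@H]4[C@@]3(O[Si](CC)(CC)CC)C(C)C(=O)OC(C)(C)C
F6 | step 29 | (2R)-propargylic alcohol | C[Si](C)(C)C#C[C@H](O)[C@@]1(C)[C@H]2O[C@H]2[C@@H](OC(=O)CCC)[C@@](C)(O[Si](C)(C)C)[C@@H]1[C@@H]3O[C@@H]4OC(C)(C)O[C@@H]4[C@@]3(O[Si](CC)(CC)CC)C(C)C(=O)OC(C)(C)C
F7 | step 29 | lactol with 7,8-O-isopropylidene group | C[Si](C)(C)C#C[C@H](O)[C@@]1(C)[C@H]2O[C@H]2[C@@H](OC(=O)CCC)[C@@](C)(O)[C@@H]1[C@@H]3OC(O)[C@@H]4OC(C)(C)O[C@]34C(C)C(=O)OC(C)(C)C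
F8 | step 29 | 6,9-diol (open chain, 7,8-acetonide) | C[Si](C)(C)C#C[C@H](O)[C@@]1(C)[C@H]2O[C@H]2[C@@H](OC(=O)CCC)[C@@](C)(O)[C@@H]1[C@H](O)[C@]3(OC(C)(C)O[C@H]3CO)C(C)C(=O)OC(C)(C)C
F9 | step 29 | 6-O-triethylsilyl ether of F8 | C[Si](C)(C)C#C[C@H](O)[C@@]1(C)[C@H]2O[C@H]2[C@@H](OC(=O)CCC)[C@@](C)(O)[C@@H]1[C@H](O)[C@]3(OC(C)(C)O[C@H]3CO[Si](CC)(CC)CC)C(C)C(=O)OC(C)(C)C
F10 | step 29 | 2,9-diacetate of F9 | C[Si](C)(C)C#C[C@H](OC(C)=O)[C@@]1(C)[C@H]2O[C@H]2[C@@H](OC(=O)CCC)[C@@](C)(O)[C@@H]1[C@H](OC(C)=O)[C@]3(OC(C)(C)O[C@H]3CO[Si](CC)(CC)CC)C(C)C(=O)OC(C)(C)C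
F11 | step 29 | lactone primary alcohol (C17 epimers) | C[Si](C)(C)C#C[C@H](OC(C)=O)[C@@]1(C)[C@H]2O[C@H]2[C@@H](OC(=O)CCC)[C@@](C)(O)[C@@H]1[C@H](OC(C)=O)[C@]1(O)C(C)C(=O)O[C@H]1CO
F12 | step 29 | (17R)-lactone primary alcohol | C[Si](C)(C)C#C[C@H](OC(C)=O)[C@@]1(C)[C@H]2O[C@H]2[C@@H](OC(=O)CCC)[C@@](C)(O)[C@@H]1[C@H](OC(C)=O)[C@]1(O)[C@@H](C)C(=O)O[C@H]1CO
F13 | step 29 | enyne with 2-(trimethylsilyl)ethenyl terminus | C=C([Si](C)(C)C)C#C[C@H](OC(C)=O)[C@@]1(C)[C@H]2O[C@H]2[C@@H](OC(=O)CCC)[C@@](C)(O)[C@@H]1[C@H](OC(C)=O)[C@]1(O)[C@@H](C)C(=O)O[C@H]1CO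
F14 | step 29 | (3Z)-2-silyl-1,3-diene | C=C([Si](C)(C)C)/C=C\[C@H](OC(C)=O)[C@@]1(C)[C@H]2O[C@H]2[C@@H](OC(=O)CCC)[C@@](C)(O)[C@@H]1[C@H](OC(C)=O)[C@]1(O)[C@@H](C)C(=O)O[C@H]1CO
F15 | step 29 | (3Z)-2-iodo-1,3-diene | C=C(I)/C=C\[C@H](OC(C)=O)[C@@]1(C)[C@H]2O[C@H]2[C@@H](OC(=O)CCC)[C@@](C)(O)[C@@H]1[C@H](OC(C)=O)[C@]1(O)[C@@H](C)C(=O)O[C@H]1CO
F16 | step 29 | C6 aldehyde | C=C(I)/C=C\[C@H](OC(C)=O)[C@@]1(C)[C@H]2O[C@H]2[C@@H](OC(=O)CCC)[C@@](C)(O)[C@@H]1[C@H](OC(C)=O)[C@]1(O)[C@@H](C)C(=O)O[C@H]1C=O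
F17 | step 29 | macrocyclic (6R)-alcohol | C=C1/C=C\[C@H](OC(C)=O)[C@@]2(C)[C@H]3O[C@H]3[C@@H](OC(=O)CCC)[C@@](C)(O)[C@@H]2[C@H](OC(C)=O)[C@]2(O)[C@@H](C)C(=O)O[C@H]2[C@@H]1O
F18 | step 29 | macrocyclic C6 ketone | C=C1/C=C\[C@H](OC(C)=O)[C@@]2(C)[C@H]3O[C@H]3[C@@H](OC(=O)CCC)[C@@](C)(O)[C@@H]2[C@H](OC(C)=O)[C@]2(O)[C@@H](C)C(=O)O[C@H]2C1=O
F19 | step 27 | (17R)-N-acyl oxazolidinone adduct of 4 | CC(C)(C)[Si](c1ccccc1)(c1ccccc1)OC[C@@H]2O[C@@H]3OC(C)(C)O[C@@H]3[C@@]2(O)[C@@H](C)C(=O)N4[C@@H](Cc5ccccc5)COC4=O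
F20 | step 27 | (17R)-carboxylic acid | CC(C)(C)[Si](c1ccccc1)(c1ccccc1)OC[C@@H]2O[C@@H]3OC(C)(C)O[C@@H]3[C@@]2(O)[C@@H](C)C(=O)O
F21 | step 27 | (17R)-epimer of 5 | CC(C)(C)[Si](c1ccccc1)(c1ccccc1)OC[C@@H]2O[C@@H]3OC(C)(C)O[C@@H]3[C@@]2(O)[C@@H](C)C(=O)OC(C)(C)C
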